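**Retrosynthetic overview**

1. The target is (6S,9S,10S)-2,10-dibromochamigra-2,7-dien-9-ol: ring B = C1–C6 with the C2(Br)=C3(CH3) alkene, C6 is the spiro carbon, ring A = C6–C11 with C7(CH3)=C8, C9–OH, C10–Br and the C11 gem-dimethyl group. The last operations are C2 enol triflate → C2 bromide and desilylation at C9.
2. The ring B bromoalkene comes from a 2-methyl enone (C2=O, C3=C4) by conjugate hydride addition and O-triflation of the regiodefined C2=C3 enolate; that enone comes from hydrolysis of the ring-closure product.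
3. Key disconnection: the C6–C7 bond, made by an intramolecular Heck reaction of a (Z)-alkenyl iodide (C7) onto the C5=C6 alkene of a preformed ring B. Ring B is made first (Birch reduction of an anisole); ring A is closed in the key step.
4. Enabling feature: C2, the bromine-bearing alkene carbon of ring B, is 1,3 to the spiro carbon C6. It is carried as a carbonyl masked as a dioxolane (a ring absent from the target, cleaved later) that holds the ring B alkene at C5=C6. Palladium therefore lands on C5, the trans C9–O/C10–Br pair next to the C11 gem-dimethyl group relays its configuration to C6, and the alkene moves to where it unlocks C2/C3.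
5. The cyclisation precursor comes from an aryl bromide and prenal (C11), an organocatalytic α-bromination (C10), an oxazaborolidine reduction of an ynone (C9) and trans-hydrosilylation/iododesilylation (Z-alkenyl iodide).

Key step: step 12

Remark: locants C1–C11 are chamigrane locants as defined above; the C3 methyl centre formed in step 3 is carried as a mixture of both epimers (written 3RS or 10RS) until it becomes sp2 in step 13, and the change of the C6 descriptor from R (18, 19) to S (20 onward) is a priority effect only.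
Remark: the facial sense of the organocatalytic bromination (step 5) and of the oxazaborolidine reduction (step 8) is taken from the accepted models; should either prove opposite, the enantiomeric catalyst is used.

**Step 1**
Reactants: 1 4-bromo-2-methoxy-1-methylbenzene; 2 3-methylbut-2-enal
Product: 6 3-(3-methoxy-4-methylphenyl)-3-methylbutan-1-ol, via arylmagnesium bromide 3 (not isolated), via silyl enol ether 4 (not isolated), via aldehyde 5 (not isolated)
Conditions: Mg, THF, reflux; CuBr·SMe2 (10 mol %), TMSCl, 2, THF, −78 → −20 °C; 1 M HCl; NaBH4, MeOH, 0 °C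
Reagents that add atoms: none
Why: Copper-catalysed, silyl chloride-assisted conjugate addition of the aryl Grignard reagent to the β,β-disubstituted enal should build the quaternary carbon C11, and sodium borohydride reduction masks the aldehyde as the alcohol for the dissolving-metal step; no stereocentre is formed.

**Step 2**
Reactants: 6 3-(3-methoxy-4-methylphenyl)-3-methylbutan-1-ol
Product: 7 3-(5-methoxy-4-methylcyclohexa-1,4-dien-1-yl)-3-methylbutan-1-ol
Conditions: Li, NH3 (l), THF, t-BuOH, −78 → −33 °C; NH4Cl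
Reagents that add atoms: none
Why: Birch reduction of the anisole should leave the donor-substituted carbons sp2 and so give the 1-methoxy-1,4-diene with the enol ether at C2=C3 and the isolated alkene at C5=C6; no stereocentre is formed.

**Step 3**
Reactants: 7 3-(5-methoxy-4-methylcyclohexa-1,4-dien-1-yl)-3-methylbutan-1-ol
Product: 8 3-methyl-3-[(10RS)-10-methyl-1,4-dioxaspiro[4.5]dec-7-en-7-yl]butan-1-ol
Conditions: ethylene glycol, TsOH·H2O (2 mol %), CH2Cl2, 0 °C → rt
Reagents that add atoms: ethylene glycol OCCO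
Why: Acid-catalysed addition of the diol to the enol ether (transketalisation) should trap the C2 carbonyl as the dioxolane without letting the C5=C6 alkene move; the C3 methyl centre forms unselectively as a mixture of both epimers, which is of no consequence.

**Step 4**
Reactants: 8 3-methyl-3-[(10RS)-10-methyl-1,4-dioxaspiro[4.5]dec-7-en-7-yl]butan-1-ol
Product: 9 3-methyl-3-[(10RS)-10-methyl-1,4-dioxaspiro[4.5]dec-7-en-7-yl]butanal
Conditions: Dess–Martin periodinane, CH2Cl2, 0 °C → rt
Reagents that add atoms: none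
Why: Dess–Martin oxidation should convert the primary alcohol into the aldehyde under conditions that the dioxolane and the ring alkene tolerate; no stereocentre is formed.

**Step 5**
Reactants: 9 3-methyl-3-[(10RS)-10-methyl-1,4-dioxaspiro[4.5]dec-7-en-7-yl]butanal
Product: 10 (2S)-2-bromo-3-methyl-3-[(10RS)-10-methyl-1,4-dioxaspiro[4.5]dec-7-en-7-yl]butanal
Conditions: (2R,5R)-2,5-diphenylpyrrolidine (20 mol %), 4,4-dibromo-2,6-di-tert-butylcyclohexa-2,5-dien-1-one, PhCO2H (20 mol %), CH2Cl2/pentane, −40 °C; used at once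
Reagents that add atoms: 4,4-dibromo-2,6-di-tert-butylcyclohexa-2,5-dien-1-one CC(C)(C)C1=CC(Br)(Br)C=C(C1=O)C(C)(C)C
Why: Enamine-catalysed electrophilic α-bromination of the aldehyde by the C2-symmetric pyrrolidine, which shields one enamine face, should set C10 as the (S)-bromide, the adjacent quaternary carbon slowing enolisation of the product.

**Step 6**
Reactants: 10 (2S)-2-bromo-3-methyl-3-[(10RS)-10-methyl-1,4-dioxaspiro[4.5]dec-7-en-7-yl]butanal; 11 prop-1-yn-1-ylmagnesium bromide
Product: 12 (4RS,5S)-5-bromo-6-methyl-6-[(10RS)-10-methyl-1,4-dioxaspiro[4.5]dec-7-en-7-yl]hept-2-yn-4-ol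
Conditions: THF, −78 °C; sat. NH4Cl at −78 °C
Reagents that add atoms: none
Why: 1,2-Addition of the alkynyl Grignard reagent to the highly electrophilic α-bromo aldehyde should be fast at low temperature; the configuration of the new carbinol does not matter because it is erased in step 7.

**Step 7**
Reactants: 12 (4RS,5S)-5-bromo-6-methyl-6-[(10RS)-10-methyl-1,4-dioxaspiro[4.5]dec-7-en-7-yl]hept-2-yn-4-ol
Product: 13 (5S)-5-bromo-6-methyl-6-[(10RS)-10-methyl-1,4-dioxaspiro[4.5]dec-7-en-7-yl]hept-2-yn-4-one
Conditions: Dess–Martin periodinane, CH2Cl2, 0 °C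
Reagents that add atoms: none
Why: Dess–Martin oxidation under non-basic conditions should give the α-bromo ynone without enolisation of the C10 stereocentre.

**Step 8**
Reactants: 13 (5S)-5-bromo-6-methyl-6-[(10RS)-10-methyl-1,4-dioxaspiro[4.5]dec-7-en-7-yl]hept-2-yn-4-one
Product: 14 (4S,5S)-5-bromo-6-methyl-6-[(10RS)-10-methyl-1,4-dioxaspiro[4.5]dec-7-en-7-yl]hept-2-yn-4-ol
Conditions: (R)-2-methyl-CBS-oxazaborolidine (0.3 equiv), catecholborane, toluene, −78 °C
Reagents that add atoms: none
Why: Corey–Bakshi–Shibata reduction, in which the catalyst treats the branched bromoalkyl group as large and the alkyne as small and which is matched to the Felkin–Anh preference (hydride anti to the C–Br bond), should set C9 as (S), syn to the bromide.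

**Step 9**
Reactants: 14 (4S,5S)-5-bromo-6-methyl-6-[(10RS)-10-methyl-1,4-dioxaspiro[4.5]dec-7-en-7-yl]hept-2-yn-4-ol
Product: 15 (2Z,4S,5S)-5-bromo-6-methyl-6-[(10RS)-10-methyl-1,4-dioxaspiro[4.5]dec-7-en-7-yl]-2-(triethylsilyl)hept-2-en-4-ol
Conditions: Et3SiH, [Cp*Ru(MeCN)3]PF6 (2 mol %), CH2Cl2, 0 °C → rt
Reagents that add atoms: triethylsilane CC[SiH](CC)CC
Why: Cationic ruthenium-catalysed trans-hydrosilylation of the propargylic alcohol should place silicon on the carbon distal to the hydroxyl and add H and Si anti, which gives the (Z)-alkenylsilane needed for ring closure.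

**Step 10**
Reactants: 15 (2Z,4S,5S)-5-bromo-6-methyl-6-[(10RS)-10-methyl-1,4-dioxaspiro[4.5]dec-7-en-7-yl]-2-(triethylsilyl)hept-2-en-4-ol
Product: 16 tert-butyl{[(2Z,4S,5S)-5-bromo-6-methyl-6-[(10RS)-10-methyl-1,4-dioxaspiro[4.5]dec-7-en-7-yl]-2-(triethylsilyl)hept-2-en-4-yl]oxy}dimethylsilane
Conditions: TBSOTf, 2,6-lutidine, CH2Cl2, −78 → 0 °C
Reagents that add atoms: tert-butyldimethylsilyl trifluoromethanesulfonate CC(C)(C)[Si](C)(C)OS(=O)(=O)C(F)(F)F
Why: Silylation with the silyl triflate and a hindered pyridine base avoids an alkoxide (and so epoxide formation) and keeps the hydroxyl from iodoetherification onto the ring alkene in step 11.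

**Step 11**
Reactants: 16 tert-butyl{[(2Z,4S,5S)-5-bromo-6-methyl-6-[(10RS)-10-methyl-1,4-dioxaspiro[4.5]dec-7-en-7-yl]-2-(triethylsilyl)hept-2-en-4-yl]oxy}dimethylsilane
Product: 17 tert-butyl{[(2Z,4S,5S)-5-bromo-2-iodo-6-methyl-6-[(10RS)-10-methyl-1,4-dioxaspiro[4.5]dec-7-en-7-yl]hept-2-en-4-yl]oxy}dimethylsilane
Conditions: N-iodosuccinimide, (CF3)2CHOH, 0 °C, short reaction time
Reagents that add atoms: N-iodosuccinimide O=C1CCC(=O)N1I
Why: Electrophilic ipso-iododesilylation of the alkenylsilane in hexafluoroisopropanol should proceed with retention of alkene geometry, the β-silyl effect making this alkene far more reactive than the ring alkene.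

**Step 12**
Reactants: 17 tert-butyl{[(2Z,4S,5S)-5-bromo-2-iodo-6-methyl-6-[(10RS)-10-methyl-1,4-dioxaspiro[4.5]dec-7-en-7-yl]hept-2-en-4-yl]oxy}dimethylsilane
Product: 18 (3RS,6R,9S,10S)-10-bromo-9-[(tert-butyldimethylsilyl)oxy]chamigra-4,7-dien-2-one ethylene ketal
Conditions: Pd(OAc)2 (10 mol %), PPh3 (30 mol %), 1,2,2,6,6-pentamethylpiperidine, MeCN, 80 °C
Reagents that add atoms: none
Why: Oxidative addition of zerovalent palladium into the C7–I bond, syn carbopalladation of the ring B C5=C6 alkene (C7 to C6, palladium to C5) and syn β-hydride elimination from C4 (the only β-hydrogens, C6 being quaternary) close ring A; the closest known reaction type is the intramolecular Heck spirocyclisation of alkenyl halides onto 1-substituted cyclohexenes that creates quaternary spiro centres. Ring A closes in the 6-exo-trig mode, the 7-endo alternative being disfavoured by ring size and by the tether. The new stereocentre C6 is set by a chair-like transition state in which the palladium-bridged carbon C5 must sit pseudo-axial on the nascent ring (it eclipses the C7–Pd bond), while the C9 silyloxy and C10 bromo groups both stay equatorial, because an axial C9 substituent would be 1,3-diaxial to the axial C11 methyl and an axial C10 bromine 1,3-diaxial to the C5–Pd unit; this one chair places C1 on the face of the C10 bromine, as in the target. The step needs insertion into the alkenyl C–I bond in the presence of the secondary alkyl bromide, which the neopentyl position of that bromide and the simple triarylphosphine should secure, and it needs the ring B alkene at C5=C6 and not in conjugation at C1=C6, which the dioxolane at C2 secures, since a conjugated enone would force C1 axial and give the C6 epimer. Re-addition of the palladium hydride can only move the new alkene between C4=C5 and C3=C4, and both isomers converge in step 13.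

**Step 13**
Reactants: 18 (3RS,6R,9S,10S)-10-bromo-9-[(tert-butyldimethylsilyl)oxy]chamigra-4,7-dien-2-one ethylene ketal
Product: 20 (6S,9S,10S)-10-bromo-9-[(tert-butyldimethylsilyl)oxy]chamigra-3,7-dien-2-one, via deconjugated enone 19 (not isolated)
Conditions: TsOH·H2O (0.3 equiv), acetone/H2O, 40 °C
Reagents that add atoms: water O
Why: Acid-catalysed ketal hydrolysis followed by acid-catalysed migration of the β,γ-alkene into conjugation should give the 2-methyl enone, in which the C3 epimers (and any C3=C4 alkene isomer from step 12) converge; no stereocentre is formed.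

**Step 14**
Reactants: 20 (6S,9S,10S)-10-bromo-9-[(tert-butyldimethylsilyl)oxy]chamigra-3,7-dien-2-one
Product: 22 (6S,9S,10S)-10-bromo-9-[(tert-butyldimethylsilyl)oxy]chamigra-2,7-dien-2-yl trifluoromethanesulfonate, via lithium enolate 21 (not isolated)
Conditions: LiBH(s-Bu)3, THF, −78 °C; PhNTf2, −78 → 0 °C
Reagents that add atoms: N-phenylbis(trifluoromethanesulfonimide) O=S(=O)(N(c1ccccc1)S(=O)(=O)C(F)(F)F)C(F)(F)F
Why: Conjugate hydride addition of the hindered borohydride to the β-monosubstituted enone should generate the C2=C3 enolate regiospecifically, and O-sulfonylation with the triflimide fixes it as the tetrasubstituted enol triflate (1,4-reduction with enolate trapping).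

**Step 15**
Reactants: 22 (6S,9S,10S)-10-bromo-9-[(tert-butyldimethylsilyl)oxy]chamigra-2,7-dien-2-yl trifluoromethanesulfonate
Product: 23 (6S,9S,10S)-2,10-dibromo-9-[(tert-butyldimethylsilyl)oxy]chamigra-2,7-diene
Conditions: LiBr, [Cp*Ru(MeCN)3]OTf (5 mol %), 1,3-dimethyl-2-imidazolidinone, 100 °C
Reagents that add atoms: lithium bromide [Li+].[Br-]
Why: Ruthenium-catalysed halide exchange of alkenyl triflates should replace the triflate by bromide at the same carbon, while the neopentyl-type secondary C10 bromide is too hindered for substitution by bromide, so C10 is not scrambled.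

**Step 16**
Reactants: 23 (6S,9S,10S)-2,10-dibromo-9-[(tert-butyldimethylsilyl)oxy]chamigra-2,7-diene
Product: 24 (6S,9S,10S)-2,10-dibromochamigra-2,7-dien-9-ol
Conditions: HF·pyridine, THF, 0 °C → rt
Reagents that add atoms: none
Why: Fluoride-mediated desilylation under acidic and not basic conditions should free the C9 alcohol without closing the trans-bromohydrin to an epoxide.

**Compound list**

1 | 4-bromo-2-methoxy-1-methylbenzene | COc1cc(Br)ccc1C | starting material
2 | 3-methylbut-2-enal | CC(C)=CC=O | starting material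
3 | (3-methoxy-4-methylphenyl)magnesium bromide | COc1cc([Mg]Br)ccc1C | intermediate
4 | {[3-(3-methoxy-4-methylphenyl)-3-methylbut-1-en-1-yl]oxy}trimethylsilane | COc1cc(ccc1C)C(C)(C)C=CO[Si](C)(C)C | intermediate
5 | 3-(3-methoxy-4-methylphenyl)-3-methylbutanal | COc1cc(ccc1C)C(C)(C)CC=O | intermediate
6 | 3-(3-methoxy-4-methylphenyl)-3-methylbutan-1-ol | COc1cc(ccc1C)C(C)(C)CCO | intermediate
7 | 3-(5-methoxy-4-methylcyclohexa-1,4-dien-1-yl)-3-methylbutan-1-ol | COC1=C(C)CC=C(C1)C(C)(C)CCO | intermediate
8 | 3-methyl-3-[(10RS)-10-methyl-1,4-dioxaspiro[4.5]dec-7-en-7-yl]butan-1-ol | OCCC(C)(C)C1=CCC(C)C2(C1)OCCO2 | intermediate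
9 | 3-methyl-3-[(10RS)-10-methyl-1,4-dioxaspiro[4.5]dec-7-en-7-yl]butanal | O=CCC(C)(C)C1=CCC(C)C2(C1)OCCO2 | intermediate
10 | (2S)-2-bromo-3-methyl-3-[(10RS)-10-methyl-1,4-dioxaspiro[4.5]dec-7-en-7-yl]butanal | O=C[C@@H](Br)C(C)(C)C1=CCC(C)C2(C1)OCCO2 | intermediate
11 | prop-1-yn-1-ylmagnesium bromide | CC#C[Mg]Br | starting material
12 | (4RS,5S)-5-bromo-6-methyl-6-[(10RS)-10-methyl-1,4-dioxaspiro[4.5]dec-7-en-7-yl]hept-2-yn-4-ol | CC#CC(O)[C@@H](Br)C(C)(C)C1=CCC(C)C2(C1)OCCO2 | intermediate
13 | (5S)-5-bromo-6-methyl-6-[(10RS)-10-methyl-1,4-dioxaspiro[4.5]dec-7-en-7-yl]hept-2-yn-4-one | CC#CC(=O)[C@@H](Br)C(C)(C)C1=CCC(C)C2(C1)OCCO2 | intermediate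
14 | (4S,5S)-5-bromo-6-methyl-6-[(10RS)-10-methyl-1,4-dioxaspiro[4.5]dec-7-en-7-yl]hept-2-yn-4-ol | CC#C[C@H](O)[C@@H](Br)C(C)(C)C1=CCC(C)C2(C1)OCCO2 | intermediate
15 | (2Z,4S,5S)-5-bromo-6-methyl-6-[(10RS)-10-methyl-1,4-dioxaspiro[4.5]dec-7-en-7-yl]-2-(triethylsilyl)hept-2-en-4-ol | C/C([Si](CC)(CC)CC)=C/[C@H](O)[C@@H](Br)C(C)(C)C1=CCC(C)C2(C1)OCCO2 | intermediate
16 | tert-butyl{[(2Z,4S,5S)-5-bromo-6-methyl-6-[(10RS)-10-methyl-1,4-dioxaspiro[4.5]dec-7-en-7-yl]-2-(triethylsilyl)hept-2-en-4-yl]oxy}dimethylsilane | C/C([Si](CC)(CC)CC)=C/[C@H](O[Si](C)(C)C(C)(C)C)[C@@H](Br)C(C)(C)C1=CCC(C)C2(C1)OCCO2 | intermediate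
17 | tert-butyl{[(2Z,4S,5S)-5-bromo-2-iodo-6-methyl-6-[(10RS)-10-methyl-1,4-dioxaspiro[4.5]dec-7-en-7-yl]hept-2-en-4-yl]oxy}dimethylsilane | C/C(I)=C/[C@H](O[Si](C)(C)C(C)(C)C)[C@@H](Br)C(C)(C)C1=CCC(C)C2(C1)OCCO2 | intermediate
18 | (3RS,6R,9S,10S)-10-bromo-9-[(tert-butyldimethylsilyl)oxy]chamigra-4,7-dien-2-one ethylene ketal | CC1=C[C@H](O[Si](C)(C)C(C)(C)C)[C@@H](Br)C(C)(C)[C@]12C=CC(C)C3(C2)OCCO3 | intermediate
19 | (3RS,6R,9S,10S)-10-bromo-9-[(tert-butyldimethylsilyl)oxy]chamigra-4,7-dien-2-one | CC1=C[C@H](O[Si](C)(C)C(C)(C)C)[C@@H](Br)C(C)(C)[C@]12C=CC(C)C(=O)C2 | intermediate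
20 | (6S,9S,10S)-10-bromo-9-[(tert-butyldimethylsilyl)oxy]chamigra-3,7-dien-2-one | CC1=C[C@H](O[Si](C)(C)C(C)(C)C)[C@@H](Br)C(C)(C)[C@]12CC=C(C)C(=O)C2 | intermediate
21 | lithium (6S,9S,10S)-10-bromo-9-[(tert-butyldimethylsilyl)oxy]chamigra-2,7-dien-2-olate | CC1=C[C@H](O[Si](C)(C)C(C)(C)C)[C@@H](Br)C(C)(C)[C@]12CCC(C)=C([O-])C2.[Li+] | intermediate
22 | (6S,9S,10S)-10-bromo-9-[(tert-butyldimethylsilyl)oxy]chamigra-2,7-dien-2-yl trifluoromethanesulfonate | CC1=C[C@H](O[Si](C)(C)C(C)(C)C)[C@@H](Br)C(C)(C)[C@]12CCC(C)=C(OS(=O)(=O)C(F)(F)F)C2 | intermediate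
23 | (6S,9S,10S)-2,10-dibromo-9-[(tert-butyldimethylsilyl)oxy]chamigra-2,7-diene | CC1=C[C@H](O[Si](C)(C)C(C)(C)C)[C@@H](Br)C(C)(C)[C@]12CCC(C)=C(Br)C2 | intermediate
24 | (6S,9S,10S)-2,10-dibromochamigra-2,7-dien-9-ol, i.e. (3S,4S,6S)-4,8-dibromo-1,5,5,9-tetramethylspiro[5.5]undeca-1,8-dien-3-ol | CC1=C[C@H](O)[C@@H](Br)C(C)(C)[C@]12CCC(C)=C(Br)C2 | target

**Step count and risks**

Total step count: 16. Longest linear sequence: 16 steps (from 1).

The three steps most likely to fail:

Step 12. Carbopalladation of the hindered trisubstituted alkene next to the quaternary C11 may be slow, so that proto-deiodination or palladium hydride side reactions compete, or facial control may be eroded. The fallback changes the ring closure from a Heck reaction to a radical conjugate addition. It sets out from 17: acid hydrolysis of the dioxolane with migration of the alkene into conjugation (TsOH·H2O, acetone/H2O) should give the conjugated enone F1. A 6-exo cyclisation of the alkenyl radical onto the enone β-carbon C6 ((Me3Si)3SiH added slowly, AIBN, benzene, 80 °C; iodine abstraction should outrun abstraction of the hindered alkyl bromine) should give the spiro ketone F2 through the same chair with both tether substituents equatorial. Here the placement of the two ring B arms is steric and no longer enforced by the palladium bridge, so the C6 configuration must be confirmed. Thermodynamic enol silylation and triflation (TMSCl, NaI, Et3N, MeCN; MeLi; PhNTf2) bring the route back at 22.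

Step 5. The configurationally labile α-bromo aldehyde may lose enantiopurity before it is consumed, and the ring alkene may be brominated in competition. The fallback replaces organocatalysis by auxiliary control at the acid oxidation level. It sets out from 9: chlorite oxidation (NaClO2, NaH2PO4, 2-methylbut-2-ene) should give the carboxylic acid F3. Acylation of lithiated (4S)-4-benzyl-1,3-oxazolidin-2-one through the pivaloyl mixed anhydride should give the imide F4. Bromination of its boron enolate (Bu2BOTf, i-Pr2NEt; N-bromosuccinimide, −78 °C) should give the bromo imide F5. Aluminium amide transamination (AlMe3, MeONHMe·HCl) should give the Weinreb amide F6, which with 11 returns to the route at 13.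

Step 15. Halide exchange at the hindered tetrasubstituted triflate may be incomplete, and the allylic silyl ether may not survive the temperature needed. The fallback goes through tin. It sets out from 22: palladium-catalysed stannylation (Pd(PPh3)4, Me6Sn2, LiCl, THF, 60 °C) should give the alkenylstannane F7, and bromodestannylation (N-bromosuccinimide, MeCN, 0 °C) returns to the route at 23.

**Further compounds**

F1 | step 12 | (6RS)-3-{(3S,4S,5Z)-3-bromo-4-[(tert-butyldimethylsilyl)oxy]-6-iodo-2-methylhept-5-en-2-yl}-6-methylcyclohex-2-en-1-one | C/C(I)=C/[C@H](O[Si](C)(C)C(C)(C)C)[C@@H](Br)C(C)(C)C1=CC(=O)C(C)CC1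
F2 | step 12 | (3RS,6S,9S,10S)-10-bromo-9-[(tert-butyldimethylsilyl)oxy]chamigr-7-en-2-one | CC1=C[C@H](O[Si](C)(C)C(C)(C)C)[C@@H](Br)C(C)(C)[C@]12CCC(C)C(=O)C2
F3 | step 5 | 3-methyl-3-[(10RS)-10-methyl-1,4-dioxaspiro[4.5]dec-7-en-7-yl]butanoic acid | OC(=O)CC(C)(C)C1=CCC(C)C2(C1)OCCO2
F4 | step 5 | (4S)-4-benzyl-3-{3-methyl-3-[(10RS)-10-methyl-1,4-dioxaspiro[4.5]dec-7-en-7-yl]butanoyl}-1,3-oxazolidin-2-one | O=C(CC(C)(C)C1=CCC(C)C2(C1)OCCO2)N1[C@@H](Cc2ccccc2)COC1=O
F5 | step 5 | (4S)-4-benzyl-3-{(2S)-2-bromo-3-methyl-3-[(10RS)-10-methyl-1,4-dioxaspiro[4.5]dec-7-en-7-yl]butanoyl}-1,3-oxazolidin-2-one | O=C([C@@H](Br)C(C)(C)C1=CCC(C)C2(C1)OCCO2)N1[C@@H](Cc2ccccc2)COC1=O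
F6 | step 5 | (2S)-2-bromo-N-methoxy-N,3-dimethyl-3-[(10RS)-10-methyl-1,4-dioxaspiro[4.5]dec-7-en-7-yl]butanamide | CON(C)C(=O)[C@@H](Br)C(C)(C)C1=CCC(C)C2(C1)OCCO2
F7 | step 15 | (6S,9S,10S)-10-bromo-9-[(tert-butyldimethylsilyl)oxy]-2-(trimethylstannyl)chamigra-2,7-diene | CC1=C[C@H](O[Si](C)(C)C(C)(C)C)[C@@H](Br)C(C)(C)[C@]12CCC(C)=C([Sn](C)(C)C)C2
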